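## Retrosynthetic overview

1. Numbering: C1 = lactone C=O, C2–C7 along the ring, C8 = CH(CH3)–O, side chain C1′–C10′. Target ⇐ Lindlar semi-hydrogenation of the C2′≡C3′ ynoate (last step, neutral).
2. Nine-membered lactone (the only ring, closed in the penultimate step) ⇐ C4–C5 bond by SmI2 ketyl/carbonyl (pinacol) coupling of an open-chain C4 methyl ketone and C5 aldehyde; C4 and C5 are set here.
3. Keto-aldehyde ⇐ ozonolysis of a C5 vinyl group; C7–O ester ⇐ (R)-4-silyloxydec-2-ynoic acid (heptanal + methyl propiolate).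
4. C5–C8 unit ⇐ (Z)-crotylboration of the α-acyloxy aldehyde made by ozonolysis of the (S)-but-3-en-2-yl ester.
5. C1–C4 keto acid ⇐ (E)-crotylboration of methacrolein, silylation, RuO4 cleavage of both alkenes.

Assumption: the (−)-α-pinene-derived Ipc2B reagents are taken to add to the Re face of both aldehydes (Brown's rule, from memory) and (S,S)-ProPhenol to give the (R)-carbinol; if a first run shows otherwise, the antipodal reagent or ligand is used.

## Route

Step 1
Reactants: 1 methacrolein; 2 trans-but-2-ene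
Product: 4 (3R,4R)-2,4-dimethylhexa-1,5-dien-3-ol, via (E)-crotylbis(isopinocampheyl)borane 3 (not isolated)
Conditions: 2, KOtBu, n-BuLi, THF, −78 → −45 °C; (+)-Ipc2BOMe [from (−)-α-pinene], −78 °C; BF3·OEt2; then 1, −78 °C; NaOH, H2O2, 0 °C → rt
Reagents that add atoms: none
Why: Brown crotylboration through a closed chair transition state: the E-crotyl geometry gives the anti C2-methyl/C3-hydroxyl pair and the (−)-α-pinene-derived Ipc ligands direct addition to the Re face of the enal, which fixes both new stereocentres as (3R,4R).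

Step 2
Reactants: 4 (3R,4R)-2,4-dimethylhexa-1,5-dien-3-ol
Product: 5 tert-butyl{[(3R,4R)-2,4-dimethylhexa-1,5-dien-3-yl]oxy}dimethylsilane
Conditions: TBSOTf, 2,6-lutidine, CH2Cl2, −78 → 0 °C
Reagents that add atoms: tert-butyldimethylsilyl triflate CC(C)(C)[Si](C)(C)OS(=O)(=O)C(F)(F)F
Why: Silyl ether formation with the triflate silylates the hindered secondary allylic alcohol cleanly, so that C3–OH is masked during acid formation and esterification; no stereocentre is touched.

Step 3
Reactants: 5 tert-butyl{[(3R,4R)-2,4-dimethylhexa-1,5-dien-3-yl]oxy}dimethylsilane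
Product: 6 (2S,3R)-3-[(tert-butyldimethylsilyl)oxy]-2-methyl-4-oxopentanoic acid
Conditions: RuCl3·xH2O (5 mol%), NaIO4 (10 equiv), CCl4/MeCN/H2O, 0 °C → rt
Reagents that add atoms: sodium periodate [Na+].[O-]I(=O)(=O)=O; water O
Why: Sharpless RuO4 oxidative cleavage converts the vinyl group into the carboxylic acid and the isopropenyl group into the methyl ketone in one operation under acidic, non-enolising conditions that leave the TBS ether and the C2/C3 stereocentres intact.

Step 4
Reactants: 6 (2S,3R)-3-[(tert-butyldimethylsilyl)oxy]-2-methyl-4-oxopentanoic acid; 7 (S)-but-3-en-2-ol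
Product: 8 (2S)-but-3-en-2-yl (2S,3R)-3-[(tert-butyldimethylsilyl)oxy]-2-methyl-4-oxopentanoate
Conditions: DCC, DMAP (10 mol%), CH2Cl2, 0 °C
Reagents that add atoms: none
Why: Steglich esterification of an unhindered secondary alcohol is fast at 0 °C, so the β-silyloxy γ-keto acid is not exposed long enough to eliminate or epimerise, and the C8 stereocentre comes unchanged from 7 because only the acyl C–O bond is formed.

Step 5
Reactants: 8 (2S)-but-3-en-2-yl (2S,3R)-3-[(tert-butyldimethylsilyl)oxy]-2-methyl-4-oxopentanoate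
Product: 10 (2S)-1-oxopropan-2-yl (2S,3R)-3-[(tert-butyldimethylsilyl)oxy]-2-methyl-4-oxopentanoate, via ozonide 9 (not isolated)
Conditions: O3, CH2Cl2, −78 °C; Me2S, −78 °C → rt; used crude
Reagents that add atoms: ozone [O-][O+]=O
Why: Ozonolysis (Criegee) of the only alkene gives the α-acyloxy aldehyde without touching ketone, ester or silyl ether, and the configurationally labile aldehyde is used crude.

Step 6
Reactants: 10 (2S)-1-oxopropan-2-yl (2S,3R)-3-[(tert-butyldimethylsilyl)oxy]-2-methyl-4-oxopentanoate; 11 cis-but-2-ene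
Product: 13 (2S,3R,4S)-3-hydroxy-4-methylhex-5-en-2-yl (2S,3R)-3-[(tert-butyldimethylsilyl)oxy]-2-methyl-4-oxopentanoate, via (Z)-crotylbis(isopinocampheyl)borane 12 (not isolated)
Conditions: 11, KOtBu, n-BuLi, THF, −78 → −45 °C; (+)-Ipc2BOMe, −78 °C; BF3·OEt2; then 10, −78 °C, 3 h; NaBO3·4H2O, THF/H2O, 0 °C → rt
Reagents that add atoms: none
Why: Brown crotylboration: the Z-crotylborane reacts through the chair transition state to give the syn C6-methyl/C7-hydroxyl pair, its Re-face preference coincides with Felkin–Anh attack anti to the C8–O bond (7,8-anti, matched case) so that C6 (S) and C7 (R) are set together, and at −78 °C the aldehyde reacts far faster than the hindered α-silyloxy ketone.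

Step 7
Reactants: 14 heptanal; 15 methyl propiolate
Product: 16 methyl (4R)-4-hydroxydec-2-ynoate
Conditions: Me2Zn (3 equiv), (S,S)-ProPhenol (10 mol%), Ph3PO (20 mol%), toluene, 4 °C; aq NH4Cl
Reagents that add atoms: none
Why: Trost dinuclear zinc–ProPhenol alkynylation: the chiral zinc alkynylide complex delivers the propiolate to the Si face of heptanal, which sets the (R)-carbinol (C4′).

Step 8
Reactants: 16 methyl (4R)-4-hydroxydec-2-ynoate
Product: 17 methyl (4R)-4-[(tert-butyldimethylsilyl)oxy]dec-2-ynoate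
Conditions: TBSCl, imidazole, DMF, rt
Reagents that add atoms: tert-butyldimethylsilyl chloride CC(C)(C)[Si](C)(C)Cl
Why: Silylation (TBSCl/imidazole) of the unhindered propargylic alcohol protects C4′–OH for the later acylation; the stereocentre is not involved.

Step 9
Reactants: 17 methyl (4R)-4-[(tert-butyldimethylsilyl)oxy]dec-2-ynoate
Product: 18 (4R)-4-[(tert-butyldimethylsilyl)oxy]dec-2-ynoic acid
Conditions: LiOH, THF/H2O, 0 °C; then 1 M HCl to pH 3
Reagents that add atoms: lithium hydroxide [Li+].[OH-]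
Why: Saponification of the methyl ynoate with LiOH at 0 °C is faster than conjugate addition to the shielded triple bond and leaves the TBS ether and the C4′ stereocentre untouched.

Step 10
Reactants: 13 (2S,3R,4S)-3-hydroxy-4-methylhex-5-en-2-yl (2S,3R)-3-[(tert-butyldimethylsilyl)oxy]-2-methyl-4-oxopentanoate; 18 (4R)-4-[(tert-butyldimethylsilyl)oxy]dec-2-ynoic acid
Product: 19 (2S,3R,4S)-2-{[(2S,3R)-3-[(tert-butyldimethylsilyl)oxy]-2-methyl-4-oxopentanoyl]oxy}-4-methylhex-5-en-3-yl (4R)-4-[(tert-butyldimethylsilyl)oxy]dec-2-ynoate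
Conditions: DCC, DMAP (20 mol%), CH2Cl2, −20 → 0 °C
Reagents that add atoms: none
Why: Steglich esterification acylates the hindered C7 hydroxyl while the larger keto-acyl group stays on the less hindered C8 oxygen, and the acid is used as the ynoic acid because a (Z)-enoic acid would isomerise under acyl-transfer catalysis; no stereocentre is touched.

Step 11
Reactants: 19 (bis-TBS diester)
Product: 20 (2S,3R,4S)-2-{[(2S,3R)-3-hydroxy-2-methyl-4-oxopentanoyl]oxy}-4-methylhex-5-en-3-yl (4R)-4-hydroxydec-2-ynoate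
Conditions: HF·pyridine, pyridine, THF, 0 °C → rt
Reagents that add atoms: none
Why: Fluoride-mediated desilylation with buffered HF·pyridine removes both secondary TBS ethers without acyl migration or ester cleavage, which frees C3–OH as the chelating group for the ring closure and C4′–OH of the side chain.

Step 12
Reactants: 20 (diol diester with terminal vinyl group)
Product: 22 (2R,3R,4S)-4-{[(2S,3R)-3-hydroxy-2-methyl-4-oxopentanoyl]oxy}-2-methyl-1-oxopentan-3-yl (4R)-4-hydroxydec-2-ynoate, via ozonide 21 (not isolated)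
Conditions: O3, CH2Cl2, −78 °C (Sudan Red 7B end point); Me2S, −78 → 0 °C; used crude at once
Reagents that add atoms: ozone [O-][O+]=O
Why: Ozonolysis is chemoselective for the terminal alkene because the electron-poor conjugated alkyne reacts orders of magnitude more slowly, and the β-acyloxy aldehyde formed is used at once without chromatography so that C6 does not epimerise or eliminate.

Step 13
Reactants: 22 (C4 methyl ketone / C5 aldehyde diester)
Product: 24 (3S,4R,5R,6S,7S,8R,9S)-4,5,6-trihydroxy-3,5,7,9-tetramethyl-2-oxooxonan-8-yl (4R)-4-hydroxydec-2-ynoate, via samarium ketyl 23 (not isolated)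
Conditions: SmI2 (2.4 equiv, 0.1 M in THF) added slowly to 22 (2 mM in THF), −78 → −30 °C; aq NH4Cl at −78 °C
Reagents that add atoms: none
Why: SmI2 pinacol (ketyl–carbonyl) macrocyclisation: single-electron transfer to the samarium-chelated α-hydroxy ketone gives the C4 ketyl radical 23, which adds to the samarium-bound C5 aldehyde to close the nine-membered lactone, the O3–Sm–O4 chelate directing C–C bond formation anti to the C2 arm (3,4-syn, 4R), the aldehyde reacting on its Felkin–Anh face (5,6-syn, 5S) and the ring arms staying apart across the new bond (trans-glycol, as in medium-ring pinacol closures), while without HMPA or a proton donor at low temperature the ynoate and the esters are not reduced.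

Step 14
Reactants: 24 (macrolide ynoate)
Product: 25 (3S,4R,5R,6S,7S,8R,9S)-4,5,6-trihydroxy-3,5,7,9-tetramethyl-2-oxooxonan-8-yl (2Z,4R)-4-hydroxydec-2-enoate
Conditions: H2 (1 atm), Lindlar catalyst (Pd/CaCO3, Pb), quinoline (cat.), EtOAc, 0 °C → rt; filtration through Celite, no acid wash
Reagents that add atoms: none
Why: Lindlar semi-hydrogenation adds hydrogen syn to the ynoate and gives the (Z)-enoate only in the last step under neutral conditions, so that the lactonisation-prone (Z)-γ-hydroxy enoate and the nine-membered lactone never meet acid, base or fluoride; no stereocentre is touched.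

## Compound list

1 | methacrolein | CC(=C)C=O | starting material
2 | trans-but-2-ene | C/C=C/C | starting material
3 | (E)-crotylbis(isopinocampheyl)borane, Ipc from (−)-α-pinene | C/C=C/CB([C@H]1C[C@H]2C[C@@H]([C@@H]1C)C2(C)C)[C@H]1C[C@H]2C[C@@H]([C@@H]1C)C2(C)C | intermediate
4 | (3R,4R)-2,4-dimethylhexa-1,5-dien-3-ol | C=C(C)[C@H](O)[C@H](C)C=C | intermediate
5 | tert-butyl{[(3R,4R)-2,4-dimethylhexa-1,5-dien-3-yl]oxy}dimethylsilane | C=C(C)[C@H](O[Si](C)(C)C(C)(C)C)[C@H](C)C=C | intermediate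
6 | (2S,3R)-3-[(tert-butyldimethylsilyl)oxy]-2-methyl-4-oxopentanoic acid | CC(=O)[C@H](O[Si](C)(C)C(C)(C)C)[C@H](C)C(=O)O | intermediate
7 | (S)-but-3-en-2-ol | C[C@H](O)C=C | starting material
8 | (2S)-but-3-en-2-yl (2S,3R)-3-[(tert-butyldimethylsilyl)oxy]-2-methyl-4-oxopentanoate | CC(=O)[C@H](O[Si](C)(C)C(C)(C)C)[C@H](C)C(=O)O[C@H](C=C)C | intermediate
9 | ozonide (1,2,4-trioxolane) of 8, ozonide carbon unassigned | CC(=O)[C@H](O[Si](C)(C)C(C)(C)C)[C@H](C)C(=O)O[C@H](C1OCOO1)C | intermediate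
10 | (2S)-1-oxopropan-2-yl (2S,3R)-3-[(tert-butyldimethylsilyl)oxy]-2-methyl-4-oxopentanoate | CC(=O)[C@H](O[Si](C)(C)C(C)(C)C)[C@H](C)C(=O)O[C@H](C=O)C | intermediate
11 | cis-but-2-ene | C/C=C\C | starting material
12 | (Z)-crotylbis(isopinocampheyl)borane, Ipc from (−)-α-pinene | C/C=C\CB([C@H]1C[C@H]2C[C@@H]([C@@H]1C)C2(C)C)[C@H]1C[C@H]2C[C@@H]([C@@H]1C)C2(C)C | intermediate
13 | (2S,3R,4S)-3-hydroxy-4-methylhex-5-en-2-yl (2S,3R)-3-[(tert-butyldimethylsilyl)oxy]-2-methyl-4-oxopentanoate | CC(=O)[C@H](O[Si](C)(C)C(C)(C)C)[C@H](C)C(=O)O[C@H]([C@H](O)[C@@H](C)C=C)C | intermediate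
14 | heptanal | CCCCCCC=O | starting material
15 | methyl propiolate | C#CC(=O)OC | starting material
16 | methyl (4R)-4-hydroxydec-2-ynoate | CCCCCC[C@@H](O)C#CC(=O)OC | intermediate
17 | methyl (4R)-4-[(tert-butyldimethylsilyl)oxy]dec-2-ynoate | CCCCCC[C@@H](O[Si](C)(C)C(C)(C)C)C#CC(=O)OC | intermediate
18 | (4R)-4-[(tert-butyldimethylsilyl)oxy]dec-2-ynoic acid | CCCCCC[C@@H](O[Si](C)(C)C(C)(C)C)C#CC(=O)O | intermediate
19 | (2S,3R,4S)-2-{[(2S,3R)-3-[(tert-butyldimethylsilyl)oxy]-2-methyl-4-oxopentanoyl]oxy}-4-methylhex-5-en-3-yl (4R)-4-[(tert-butyldimethylsilyl)oxy]dec-2-ynoate | CCCCCC[C@@H](O[Si](C)(C)C(C)(C)C)C#CC(=O)O[C@H]([C@@H](C)C=C)[C@H](C)OC(=O)[C@@H](C)[C@@H](O[Si](C)(C)C(C)(C)C)C(C)=O | intermediate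
20 | (2S,3R,4S)-2-{[(2S,3R)-3-hydroxy-2-methyl-4-oxopentanoyl]oxy}-4-methylhex-5-en-3-yl (4R)-4-hydroxydec-2-ynoate | CCCCCC[C@@H](O)C#CC(=O)O[C@H]([C@@H](C)C=C)[C@H](C)OC(=O)[C@@H](C)[C@@H](O)C(C)=O | intermediate
21 | ozonide (1,2,4-trioxolane) of 20, ozonide carbon unassigned | CCCCCC[C@@H](O)C#CC(=O)O[C@H]([C@@H](C)C1OCOO1)[C@H](C)OC(=O)[C@@H](C)[C@@H](O)C(C)=O | intermediate
22 | (2R,3R,4S)-4-{[(2S,3R)-3-hydroxy-2-methyl-4-oxopentanoyl]oxy}-2-methyl-1-oxopentan-3-yl (4R)-4-hydroxydec-2-ynoate | CCCCCC[C@@H](O)C#CC(=O)O[C@H]([C@@H](C)C=O)[C@H](C)OC(=O)[C@@H](C)[C@@H](O)C(C)=O | intermediate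
23 | samarium(III) ketyl of 22 (radical at C4, O–SmI2) | CCCCCC[C@@H](O)C#CC(=O)O[C@H]([C@@H](C)C=O)[C@H](C)OC(=O)[C@@H](C)[C@@H](O)[C](C)O[Sm](I)I | intermediate
24 | (3S,4R,5R,6S,7S,8R,9S)-4,5,6-trihydroxy-3,5,7,9-tetramethyl-2-oxooxonan-8-yl (4R)-4-hydroxydec-2-ynoate | CCCCCC[C@@H](O)C#CC(=O)O[C@@H]1[C@@H](C)[C@H](O)[C@@](C)(O)[C@H](O)[C@H](C)C(=O)O[C@H]1C | intermediate
25 | (3S,4R,5R,6S,7S,8R,9S)-4,5,6-trihydroxy-3,5,7,9-tetramethyl-2-oxooxonan-8-yl (2Z,4R)-4-hydroxydec-2-enoate | CCCCCC[C@@H](O)/C=C\C(=O)O[C@@H]1[C@@H](C)[C@H](O)[C@@](C)(O)[C@H](O)[C@H](C)C(=O)O[C@H]1C | target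

## Step count and risks

Total steps: 14. Longest linear sequence: 11 (steps 1–6 and 10–14).

Steps most likely to fail, each with one fallback:

**Step 13 (SmI2 ring closure).** The ynoate or the free propargylic alcohol may be reduced, the α-ketol may be deoxygenated, the samarium alkoxides may translactonise, or the C4/C5 diastereoselectivity may be low. The fallback sets out from 13 and comes back at 24; it closes the ring before the side chain is attached, so excess reductant and additives can be used. Compound 13 is treated with 4-methoxybenzyl trichloroacetimidate and catalytic Sc(OTf)3 to give the C7 4-methoxybenzyl ether F1. HF·pyridine then frees C3–OH to give ketol F2, and ozonolysis (Sudan Red end point) gives keto-aldehyde F3. The same SmI2 closure gives the 7-O-PMB macrolide triol F4. TESOTf/2,6-lutidine at −78 °C protects the two secondary hydroxyls as the bis(triethylsilyl) ether F5, and DDQ in CH2Cl2/pH 7 buffer gives the C7 alcohol F6. DCC/DMAP with 18 gives the ynoate ester F7, and HF·pyridine returns 24.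

**Step 6 (crotylboration of the α-acyloxy aldehyde).** Aldehyde 10 may epimerise, the acyl group may migrate on work-up, or the ketone may react. The fallback sets out from 7 and comes back at 13; it builds the C5–C8 unit before the ester. Alcohol 7 is silylated (TBSCl, imidazole) to the silyl ether F8 and ozonised to (S)-2-silyloxypropanal F9. Crotylboration with 12 gives the homoallylic alcohol F10, and TBAF gives the diol F11. F11 is acylated with 6 (DCC, DMAP, −20 °C) at its less hindered C8 hydroxyl to give 13.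

**Step 10 (acylation of the hindered C7–OH with the ynoic acid).** The bulky silyloxy ynoic acid may give N-acylurea or DMAP adducts instead of the ester. The fallback sets out from 13 and comes back at 20; it builds the side chain on the ester. Compound 13 is acylated with propiolic acid (DIC, CH2Cl2, −20 °C) to the propiolate F12. The ProPhenol/Me2Zn alkynylation of heptanal 14 with F12 gives the (R)-propargylic alcohol F13, and the desilylation conditions of step 11 then give 20.

## Further compounds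

F1 | step 13 | 7-O-(4-methoxybenzyl) ether of 13 | CC(=O)[C@H](O[Si](C)(C)C(C)(C)C)[C@H](C)C(=O)O[C@H]([C@H](OCc1ccc(OC)cc1)[C@@H](C)C=C)C
F2 | step 13 | C3-hydroxy ketol from F1 (TBS removed) | CC(=O)[C@H](O)[C@H](C)C(=O)O[C@H]([C@H](OCc1ccc(OC)cc1)[C@@H](C)C=C)C
F3 | step 13 | C5 aldehyde from F2 (keto-aldehyde) | CC(=O)[C@H](O)[C@H](C)C(=O)O[C@H]([C@H](OCc1ccc(OC)cc1)[C@@H](C)C=O)C
F4 | step 13 | (3S,4R,5R,6S,7S,8R,9S)-4,5,6-trihydroxy-8-[(4-methoxybenzyl)oxy]-3,5,7,9-tetramethyloxonan-2-one | COc1ccc(CO[C@@H]2[C@@H](C)[C@H](O)[C@@](C)(O)[C@H](O)[C@H](C)C(=O)O[C@H]2C)cc1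
F5 | step 13 | 4,6-bis-O-triethylsilyl ether of F4 (oxonane numbering) | COc1ccc(CO[C@@H]2[C@@H](C)[C@H](O[Si](CC)(CC)CC)[C@@](C)(O)[C@H](O[Si](CC)(CC)CC)[C@H](C)C(=O)O[C@H]2C)cc1
F6 | step 13 | 8-hydroxy compound from F5 (PMB removed) | O[C@@H]1[C@@H](C)[C@H](O[Si](CC)(CC)CC)[C@@](C)(O)[C@H](O[Si](CC)(CC)CC)[C@H](C)C(=O)O[C@H]1C
F7 | step 13 | 8-O-[(4R)-4-(tert-butyldimethylsilyloxy)dec-2-ynoyl] ester of F6 | CCCCCC[C@@H](O[Si](C)(C)C(C)(C)C)C#CC(=O)O[C@@H]1[C@@H](C)[C@H](O[Si](CC)(CC)CC)[C@@](C)(O)[C@H](O[Si](CC)(CC)CC)[C@H](C)C(=O)O[C@H]1C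
F8 | step 6 | (S)-(but-3-en-2-yloxy)(tert-butyl)dimethylsilane | C[C@H](O[Si](C)(C)C(C)(C)C)C=C
F9 | step 6 | (S)-2-[(tert-butyldimethylsilyl)oxy]propanal | C[C@H](O[Si](C)(C)C(C)(C)C)C=O
F10 | step 6 | (2S,3R,4S)-2-[(tert-butyldimethylsilyl)oxy]-4-methylhex-5-en-3-ol | C[C@H](O[Si](C)(C)C(C)(C)C)[C@H](O)[C@@H](C)C=C
F11 | step 6 | (2S,3R,4S)-4-methylhex-5-ene-2,3-diol | C[C@H](O)[C@H](O)[C@@H](C)C=C
F12 | step 10 | C7 propiolate ester of 13 | C#CC(=O)O[C@H]([C@@H](C)C=C)[C@H](C)OC(=O)[C@@H](C)[C@@H](O[Si](C)(C)C(C)(C)C)C(C)=O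
F13 | step 10 | C7 (4R)-4-hydroxydec-2-ynoate of 13 (C3–OTBS kept) | CCCCCC[C@@H](O)C#CC(=O)O[C@H]([C@@H](C)C=C)[C@H](C)OC(=O)[C@@H](C)[C@@H](O[Si](C)(C)C(C)(C)C)C(C)=O
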